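**Retrosynthetic overview** (cyclopenta[c]pyran numbering: C1, O2, C3, C4, C4a, C5–C7, C7a; coumarin atoms primed)
1. C1–H and the pyran ring come last. The target derives from a 1-ylidene-chromane-2,4-dione by hydride delivery to the convex face, and that derives from an open 3-acyl-4-hydroxy-5-methylcoumarin carrying a 1,2-diketone arm.
2. C1–C3' bond: C-acylation of 4-hydroxy-5-methylcoumarin by a cyclopentanecarboxylic acid.
3. C3/C4 and the 1,2-diketone: an ester-tethered aldol/E1cB between an acetyl group (ozonolysis of isopropenyl) and a 4-methyl-2-oxopentyl ester.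
4. Cyclopentane: Wolff ring contraction of a 2-diazocyclohexanone, in which the CHMe carbon migrates with retention. The ketone comes from a Rh-catalysed asymmetric isopropenylation of 6-methylcyclohexenone.
5. Ring order: cyclohexanone (bought) → cyclopentane. Separately, arene → coumarin lactone (acetoacetate/crotonaldehyde annulation, aromatisation, acetate Claisen). The dihydropyran is formed last.

Assumption: racemic 6-methylcyclohex-2-en-1-one, potassium isopropenyltrifluoroborate and 1-hydroxy-4-methylpentan-2-one are taken as catalogue compounds.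

**Step 1**
Reactants: 1 6-methylcyclohex-2-en-1-one (racemic); 2 potassium trifluoro(prop-1-en-2-yl)borate
Product: 4 (2S,5S)-2-methyl-5-(prop-1-en-2-yl)cyclohexan-1-one (trans), via cis-(2R,5S) epimer 3 (not isolated)
Conditions: [Rh(cod)2]BF4 (3 mol %), (S)-BINAP (3.3 mol %), toluene/H2O 10:1, 100 °C; then K2CO3 (0.2 equiv), MeOH, rt
Reagents that add atoms: none
Why: In this Hayashi–Miyaura-type Rh(I)/BINAP asymmetric 1,4-addition the catalyst sets C5 (future C4a) as S whatever the remote C6 methyl, and base equilibration of the enolisable C2 then gives the diequatorial trans isomer (about 85:15, cis isomer removed on silica and re-equilibrated), which fixes the future C7.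

**Step 2**
Reactants: 4 (2S,5S)-2-methyl-5-(prop-1-en-2-yl)cyclohexan-1-one
Product: 6 (3R,6S)-2-diazo-6-methyl-3-(prop-1-en-2-yl)cyclohexan-1-one, via 2-trifluoroacetyl ketone 5 (not isolated)
Conditions: LiHMDS, THF, −78 °C; CF3CO2CH2CF3; aq. HCl wash; then MsN3, Et3N, H2O, MeCN, rt
Reagents that add atoms: 2,2,2-trifluoroethyl trifluoroacetate, O=C(OCC(F)(F)F)C(F)(F)F (CF3CO in 5 only); methanesulfonyl azide, CS(=O)(=O)N=[N+]=[N-] (N2 in 6)
Why: In this detrifluoroacetylative (Regitz-type) diazo transfer, kinetic enolisation and diazo formation are possible only at the CH2 flank, so the diazo carbon is the future C7a and no stereocentre is touched.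

**Step 3** (key ring contraction)
Reactants: 6 (3R,6S)-2-diazo-6-methyl-3-(prop-1-en-2-yl)cyclohexan-1-one; 7 1-hydroxy-4-methylpentan-2-one
Product: 9 4-methyl-2-oxopentyl (1R,2S,5S)-2-methyl-5-(prop-1-en-2-yl)cyclopentane-1-carboxylate, via cyclopentylidene ketene 8 (not isolated)
Conditions: hν (365 nm), 7 (2 equiv), i-Pr2NEt (0.1 equiv), CH2Cl2, 0 °C
Reagents that add atoms: none
Why: In this photochemical Wolff rearrangement the CHMe carbon shifts 1,2 from C=O to the diazo carbon with retention (the s-Z-locked cyclic diazoketone favours the concerted shift), the six-ring contracts, the ketene is esterified by the primary alcohol, and protonation anti to the larger isopropenyl group gives mainly the 1R ester, while the minor C1 epimer is carried on because this centre is re-set in step 9.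

**Step 4**
Reactants: 9 4-methyl-2-oxopentyl (1R,2S,5S)-2-methyl-5-(prop-1-en-2-yl)cyclopentane-1-carboxylate
Product: 11 (1R,2S,5R)-2-methyl-5-(6-methyl-3,4-dioxoheptan-2-yl)cyclopentane-1-carboxylic acid (side-chain C2' epimers/enol tautomer), via acetyl keto ester 10 (not isolated)
Conditions: O3, CH2Cl2, −78 °C; Me2S; then DBU (1.5 equiv), MeCN, rt; 1 M HCl work-up
Reagents that add atoms: ozone, [O-][O+]=O
Why: Ozonolysis unmasks the methyl ketone, and DBU then enolises only the doubly activated OCH2C(=O) group, whose intramolecular aldol addition (the aliphatic counterpart of the 2-acylbenzoate phenacyl-ester route to 3-acyl-4-methylisocoumarins), acyl transfer to the tertiary alkoxide and E1cB loss of carboxylate place the 1,2-dicarbonyl regiospecifically next to C4, the far less acidic ring α-CH (C4a) staying untouched.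

**Step 5**
Reactants: 12 methyl acetoacetate; 13 (E)-but-2-enal
Product: 15 methyl 6-methyl-2-oxocyclohex-3-ene-1-carboxylate, via Michael adduct 14 (not isolated)
Conditions: NaOMe (0.1 equiv), MeOH, 0 °C; then HCl (g), 0 °C → rt
Reagents that add atoms: none
Why: Michael addition of the acetoacetate C2 to the methyl-bearing β-carbon and an acid-promoted intramolecular aldol condensation (Robinson-type annulation) put CH3 next to the ester carbon, and the stereocentres vanish in step 6.

**Step 6**
Reactants: 15 methyl 6-methyl-2-oxocyclohex-3-ene-1-carboxylate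
Product: 16 methyl 2-hydroxy-6-methylbenzoate
Conditions: DDQ (1.1 equiv), 1,4-dioxane, reflux
Reagents that add atoms: none
Why: DDQ dehydrogenates the enolised cyclohexenone β-keto ester to the hydrogen-bonded salicylate (oxidative aromatisation).

**Step 7**
Reactants: 16 methyl 2-hydroxy-6-methylbenzoate
Product: 18 4-hydroxy-5-methyl-2H-chromen-2-one, via aryl acetate 17 (not isolated)
Conditions: LiHMDS (1.05 equiv), AcCl (1.05 equiv), THF, −78 → 0 °C; then LiHMDS (2.3 equiv), −78 °C → rt; 1 M HCl
Reagents that add atoms: acetyl chloride, CC(=O)Cl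
Why: O-acetylation is followed by an intramolecular Claisen (Dieckmann-type) condensation of the acetate enolate on the neighbouring ester, a non-nucleophilic amide base avoids deacetylation, and the ortho methyl becomes the 5-methyl group.

**Step 8**
Reactants: 11 (1R,2S,5R)-2-methyl-5-(6-methyl-3,4-dioxoheptan-2-yl)cyclopentane-1-carboxylic acid; 18 4-hydroxy-5-methyl-2H-chromen-2-one
Product: 20 4-hydroxy-5-methyl-3-{[(1R,2S,5R)-2-methyl-5-(6-methyl-3,4-dioxoheptan-2-yl)cyclopentyl]carbonyl}-2H-chromen-2-one, via enol lactone 19 (not isolated)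
Conditions: DCC (1.2 equiv), DMAP (1.5 equiv), CH2Cl2, 0 °C → 40 °C; 1 M HCl wash
Reagents that add atoms: none
Why: Steglich activation and DMAP-mediated O→C acyl migration (Fries-type C-acylation of 4-hydroxycoumarins) form C1–C3', the activated acid first closing to enol lactone 19, which is itself an acyl donor, and the stabilised tricarbonyl enolate being the thermodynamic sink.

**Step 9**
Reactants: 20 4-hydroxy-5-methyl-3-{[(1R,2S,5R)-2-methyl-5-(6-methyl-3,4-dioxoheptan-2-yl)cyclopentyl]carbonyl}-2H-chromen-2-one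
Product: 22 3-[(1S,4aS,7S,7aR)-4,7-dimethyl-3-(3-methylbutanoyl)-1,4a,5,6,7,7a-hexahydrocyclopenta[c]pyran-1-yl]-4-hydroxy-5-methyl-2H-chromen-2-one, via pyranylidene chromanedione 21 (not isolated)
Conditions: TsOH·H2O (10 mol %), 4 Å MS, ClCH2CH2Cl, 40 °C; then Hantzsch ester (1.05 equiv), −20 °C
Reagents that add atoms: none
Why: Proposed new method: a dehydrative pyran closure/ionic transfer hydrogenation of a 3-acyl-4-hydroxycoumarin, in which acid lets the enolised 1,5-dicarbonyl pair (C1 vinylogous acid, C3 ketone of the diketone) condense to the push–pull 1-ylidene-dihydropyran 21, whose C7a equilibrates through its 4H-pyran tautomer to the cis-fused isomer because A(1,3) strain with the chromanedione forces the C7a–C7 bond axial; O-protonated 21 is a 1-aryl oxocarbenium ion that takes hydride from the Hantzsch ester anti to that axial bond, that is on the convex face, giving 1S (H1 cis to H7a and H4a), while one equivalent of this mild donor at low temperature spares the conjugated C9 ketone and the ionisable new C1–O2 bond; the closest known reaction types are the silane reduction of hemiketals to C-glycosides through cyclic oxocarbenium ions and the Hantzsch-ester reduction of alkylidene 1,3-dicarbonyl compounds.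

**Compound list**
1 | 6-methylcyclohex-2-en-1-one (racemic) | CC1CCC=CC1=O | starting material
2 | potassium trifluoro(prop-1-en-2-yl)borate | [K+].C=C(C)[B-](F)(F)F | starting material
3 | (2R,5S)-2-methyl-5-(prop-1-en-2-yl)cyclohexan-1-one (cis) | C[C@@H]1CC[C@@H](CC1=O)C(C)=C | intermediate
4 | (2S,5S)-2-methyl-5-(prop-1-en-2-yl)cyclohexan-1-one (trans) | C[C@H]1CC[C@@H](CC1=O)C(C)=C | intermediate
5 | (3S,6S)-6-methyl-3-(prop-1-en-2-yl)-2-(trifluoroacetyl)cyclohexan-1-one (C2 enolised) | C[C@H]1CC[C@H](C(C)=C)C(C(=O)C(F)(F)F)C1=O | intermediate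
6 | (3R,6S)-2-diazo-6-methyl-3-(prop-1-en-2-yl)cyclohexan-1-one | C[C@H]1CC[C@H](C(C)=C)C(=[N+]=[N-])C1=O | intermediate
7 | 1-hydroxy-4-methylpentan-2-one | CC(C)CC(=O)CO | starting material
8 | [(2S,5R)-2-methyl-5-(prop-1-en-2-yl)cyclopentylidene]methanone (ketene) | O=C=C1[C@@H](C(C)=C)CC[C@@H]1C | intermediate
9 | 4-methyl-2-oxopentyl (1R,2S,5S)-2-methyl-5-(prop-1-en-2-yl)cyclopentane-1-carboxylate | CC(C)CC(=O)COC(=O)[C@H]1[C@@H](C(C)=C)CC[C@@H]1C | intermediate
10 | 4-methyl-2-oxopentyl (1R,2S,5S)-2-acetyl-5-methylcyclopentane-1-carboxylate | CC(C)CC(=O)COC(=O)[C@H]1[C@@H](C(C)=O)CC[C@@H]1C | intermediate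
11 | (1R,2S,5R)-2-methyl-5-(6-methyl-3,4-dioxoheptan-2-yl)cyclopentane-1-carboxylic acid (side-chain C2' unassigned) | OC(=O)[C@H]1[C@@H](C(C)C(=O)C(=O)CC(C)C)CC[C@@H]1C | intermediate
12 | methyl acetoacetate | COC(=O)CC(C)=O | starting material
13 | (E)-but-2-enal | C/C=C/C=O | starting material
14 | methyl 2-acetyl-3-methyl-5-oxopentanoate | COC(=O)C(C(C)=O)C(C)CC=O | intermediate
15 | methyl 6-methyl-2-oxocyclohex-3-ene-1-carboxylate | COC(=O)C1C(C)CC=CC1=O | intermediate
16 | methyl 2-hydroxy-6-methylbenzoate | COC(=O)c1c(C)cccc1O | intermediate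
17 | methyl 2-acetoxy-6-methylbenzoate | COC(=O)c1c(C)cccc1OC(C)=O | intermediate
18 | 4-hydroxy-5-methyl-2H-chromen-2-one | O=c1cc(O)c2c(C)cccc2o1 | intermediate
19 | (4aS,7S,7aR)-4,7-dimethyl-3-(3-methylbutanoyl)-5,6,7,7a-tetrahydrocyclopenta[c]pyran-1(4aH)-one | CC1=C(C(=O)CC(C)C)OC(=O)[C@H]2[C@@H]1CC[C@@H]2C | intermediate
20 | 4-hydroxy-5-methyl-3-{[(1R,2S,5R)-2-methyl-5-(6-methyl-3,4-dioxoheptan-2-yl)cyclopentyl]carbonyl}-2H-chromen-2-one | O=C(c1c(O)c2c(C)cccc2oc1=O)[C@H]3[C@@H](C(C)C(=O)C(=O)CC(C)C)CC[C@@H]3C | intermediate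
21 | 3-[(4aS,7S,7aR)-4,7-dimethyl-3-(3-methylbutanoyl)-5,6,7,7a-tetrahydrocyclopenta[c]pyran-1(4aH)-ylidene]-5-methylchromane-2,4-dione (C=C geometry labile) | CC1=C(C(=O)CC(C)C)OC(=C2C(=O)Oc3cccc(C)c3C2=O)[C@H]4[C@@H]1CC[C@@H]4C | intermediate
22 | 3-[(1S,4aS,7S,7aR)-4,7-dimethyl-3-(3-methylbutanoyl)-1,4a,5,6,7,7a-hexahydrocyclopenta[c]pyran-1-yl]-4-hydroxy-5-methyl-2H-chromen-2-one | CC1=C(C(=O)CC(C)C)O[C@H](c2c(O)c3c(C)cccc3oc2=O)[C@H]2[C@@H]1CC[C@@H]2C | target

**Step count:** 9 steps in total. **Longest linear sequence:** 6 steps (1, 2, 3, 4, 8, 9).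

**Steps most likely to fail**

**Step 1.** The α-branched alkenylborate may add sluggishly to the racemic 6-substituted enone, and C7 rests on an 85:15 equilibrium. The fallback sets out from 2 and comes back at 4. The same Rh/(S)-BINAP addition is run on plain cyclohex-2-en-1-one to give (S)-3-(prop-1-en-2-yl)cyclohexan-1-one F1. The methyl group is then introduced afterwards by kinetic enolate alkylation at the unhindered C6 (LDA, THF, −78 °C; MeI). The same K2CO3/MeOH equilibration (through 3) leads to 4.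

**Step 4.** The aldol addition to a methyl ketone may be slow or reversible, and C4a could epimerise if it is. The fallback sets out from 6 and comes back at 19, replacing the aldol by an olefination.
- 6 is photolysed in THF/H2O to (1R,2S,5S)-2-methyl-5-(prop-1-en-2-yl)cyclopentane-1-carboxylic acid F2.
- Ozonolysis (O3; Me2S) gives (1R,2S,5S)-2-acetyl-5-methylcyclopentane-1-carboxylic acid F3.
- Rh2(OAc)4-catalysed O–H insertion with dimethyl (1-diazo-4-methyl-2-oxopentyl)phosphonate gives 1-(dimethoxyphosphoryl)-4-methyl-2-oxopentyl (1R,2S,5S)-2-acetyl-5-methylcyclopentane-1-carboxylate F4.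
- An intramolecular Horner–Wadsworth–Emmons reaction (LiCl, DBU, MeCN) closes 19, which is isolated and fed into step 8 with DMAP/Et3N and no DCC.

**Step 9** (the proposed new step). The possible failures are incomplete dehydration, over-reduction after C1–O2 ionisation, and C1 epimerisation. The fallback uses known chemistry only; it sets out from 11 and comes back at 22.
- 11 is closed with Ac2O/NaOAc to enol lactone 19, which is now isolated.
- DIBAL-H (2.2 equiv, CH2Cl2, −78 °C, as for nepetalactone to nepetalactol) gives (4aS,7S,7aR)-3-(1-hydroxy-3-methylbutyl)-4,7-dimethyl-1,4a,5,6,7,7a-hexahydrocyclopenta[c]pyran-1-ol F5.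
- MnO2 re-oxidises only the allylic carbinol to 1-[(4aS,7S,7aR)-1-hydroxy-4,7-dimethyl-1,4a,5,6,7,7a-hexahydrocyclopenta[c]pyran-3-yl]-3-methylbutan-1-one F6.
- This lactol (the ring-chain tautomer of the aldehyde) and 18 undergo the usual amine-salt-catalysed Knoevenagel condensation/intramolecular oxa-Michael closure (EDDA, CH2Cl2, rt).
- This gives 22 together with its (1R)-epimer 3-[(1R,4aS,7S,7aR)-4,7-dimethyl-3-(3-methylbutanoyl)-1,4a,5,6,7,7a-hexahydrocyclopenta[c]pyran-1-yl]-4-hydroxy-5-methyl-2H-chromen-2-one F7. My conformational analysis suggests F7 is likely to be the major isomer here; the two are separated by HPLC.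

**Further compounds**
F1 | step 1 | (S)-3-(prop-1-en-2-yl)cyclohexan-1-one | C1CC[C@@H](CC1=O)C(C)=C
F2 | step 4 | (1R,2S,5S)-2-methyl-5-(prop-1-en-2-yl)cyclopentane-1-carboxylic acid | OC(=O)[C@H]1[C@@H](C(C)=C)CC[C@@H]1C
F3 | step 4 | (1R,2S,5S)-2-acetyl-5-methylcyclopentane-1-carboxylic acid | OC(=O)[C@H]1[C@@H](C(C)=O)CC[C@@H]1C
F4 | step 4 | 1-(dimethoxyphosphoryl)-4-methyl-2-oxopentyl (1R,2S,5S)-2-acetyl-5-methylcyclopentane-1-carboxylate | COP(=O)(OC)C(OC(=O)[C@H]1[C@@H](C(C)=O)CC[C@@H]1C)C(=O)CC(C)C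
F5 | step 9 | (4aS,7S,7aR)-3-(1-hydroxy-3-methylbutyl)-4,7-dimethyl-1,4a,5,6,7,7a-hexahydrocyclopenta[c]pyran-1-ol | CC1=C(C(O)CC(C)C)OC(O)[C@H]2[C@@H]1CC[C@@H]2C
F6 | step 9 | 1-[(4aS,7S,7aR)-1-hydroxy-4,7-dimethyl-1,4a,5,6,7,7a-hexahydrocyclopenta[c]pyran-3-yl]-3-methylbutan-1-one | CC1=C(C(=O)CC(C)C)OC(O)[C@H]2[C@@H]1CC[C@@H]2C
F7 | step 9 | 3-[(1R,4aS,7S,7aR)-4,7-dimethyl-3-(3-methylbutanoyl)-1,4a,5,6,7,7a-hexahydrocyclopenta[c]pyran-1-yl]-4-hydroxy-5-methyl-2H-chromen-2-one | CC1=C(C(=O)CC(C)C)O[C@@H](c2c(O)c3c(C)cccc3oc2=O)[C@H]2[C@@H]1CC[C@@H]2C
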